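## The problem

The target 17 is an aryltetralin lignan. A guaiacol ring (ring A, OMe on C6, free OH on C7) is fused through C4a and C8a to a saturated ring B. Ring B carries a 4-hydroxy-3,5-dimethoxyphenyl ring (ring C) on C1, acetoxymethyl groups on C2 and C3, and a methylene at C4. The three contiguous stereocentres are (1S,2R,3R), all trans. C1 is a diarylmethine with no adjacent carbonyl and cannot be corrected once set. C2 and C3, if carried as esters, are epimerisable and settle into the all-equatorial array, so C1 must be fixed absolutely and can then dictate the other two. The sensitive groups are the two phenols (the ring C phenol is para to the benzylic C1–H and oxidises easily in base and air) and the two primary acetates, which survive neither alkoxide nor hydride and must go on last, with aryl and alkyl acyl groups told apart at the end. The enabling feature is that ring A meets ring B at C8a (para to the C6 methoxy group) and at C4a (para to the C7 oxygen), while C1–C2–C3–C4 is a four-carbon chain with carboxyl-level carbons on C2 and C3. An aryl cyclopropane-1,1,2-tricarboxylate therefore maps onto C1–C4, and an ortho-dioxygenated benzene supplies C8a and C4a. The hidden difficulty is that once C1–C8a exists, two aryl rings sit on C1 and either can be acylated. The ortho carbons of a 3,5-dimethoxyaryl ring are far more nucleophilic than C4a of ring A, so ring C must pass through the ring closure in a deactivated form.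

## Retrosynthesis

**Acetates (17 from 15 through 16).** The two alkyl O–acetyl bonds are cut last because they are the most base- and hydride-labile groups. Direct acetylation of the primary alcohols of tetraol 15 beside two phenols is possible but less certain than exhaustive acetylation to 16 followed by aminolysis of the two aryl acetates, which are activated esters. The forward steps need only aryl/alkyl ester chemoselectivity.

**Hydroxymethyl groups and the C2/C3 configuration (15 from 14, 14 from 13).** The C2 and C3 side chains are taken back to methyl esters. Against carrying them as protected alcohols, esters make both centres α-acidic, so the all-trans diester 14 is reached from any mixture 13 by equilibration and no selective C–C bond formation is needed at C2 or C3. The forward steps are a methoxide equilibration and a hydride reduction that leave C1 alone.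

**C4 methylene (13 from 12).** The two C4–H bonds are traced to a ketone, which is what a Friedel–Crafts acylation leaves behind. Hydrogenolysis over palladium is the shortest removal. It is placed after the bromines of ring C are gone, because palladium and hydrogen would strip them.

**Ring C oxygenation (12 from 11).** The two aryl C–OMe bonds of ring C are cut to C–Br, and both phenols are mesylated. With methoxy groups in place, ring C would take the acyl group in the ring closure. With bromines it is the least nucleophilic ring present, and the conversion of 3,5-dibromo-4-hydroxyaryl units into syringyl units with methoxide and copper is a classical reaction. Hot methoxide also removes both mesylates, so no separate deprotection is needed. The forward step must tolerate a β-keto ester, which is carried as its enolate.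

**Key disconnection (11 from 7 and 9 through 10).** C1–C8a and C4–C4a are cut together. Cutting only C4–C4a would be the classical stepwise tetralone closure and leaves the diarylmethine stereocentre to be made separately. Cutting C1–C1' would make ring C the nucleophile and give no handle on C1. The double cut reduces ring B to cyclopropane 7 (two stereocentres from one catalytic step) and the commodity arene 9. The forward reaction must open the cyclopropane at the aryl-bearing carbon with inversion, attack para to OMe on 9, and acylate ring A and not ring C.

**Cyclopropane (7 from 6, 6 from 5, 5 from 3 and 4).** The two ring bonds to the malonate carbon are cut, leading to enal 3 and dimethyl bromomalonate 4. The amine-catalysed Michael-initiated ring closure is preferred to metal-carbene routes because it gives the trans 2-formyl-3-aryl pattern in high enantiomeric purity. Oxidation and esterification (5 to 6 to 7) then put the third carboxyl at the ester level.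

**Aromatic building blocks (3 from 2, 2 from 1; 9 from 8).** The enal C=C bond is cut by a Wittig disconnection to aldehyde 2, the mesylate of commercial 3,5-dibromo-4-hydroxybenzaldehyde 1. Arene 9 is the mesylate of guaiacol 8.

## Roads not taken

**Alternative 1:** A one-carbon malonate unit is inserted between C1 and C3 (cuts C1–C2 and C2–C3). In the forward sense a malonate diester adds 1,6 to a quinone methide generated from the ring C phenol. Pd(PPh3)4 (zerovalent palladium) then ionises an allylic carbonate on the ring A side chain, and the same malonate carbon closes ring B to give A1.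
- Merits: ring C enters with its final oxygenation, C1 is set by asymmetric catalysis under mild conditions, and there is no question of which ring closes.
- Weak points: C2 arrives as a quaternary geminal diester, so one carboxyl must be excised afterwards. C3 carries a vinyl group whose configuration is fixed in the allylation and cannot be equilibrated. Turning vinyl into acetoxymethyl needs an oxidative cleavage beside two electron-rich rings.
- Comparison: this road is better in protecting-group and redox economy for ring C, since it needs no bromine detour and no superacid. The chosen plan offers in return both side-chain carbons at the right oxidation level from the start and correction of C2 and C3 by simple equilibration.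

**Alternative 2:** C2–C3 and C1–C8a are cut. Mn(OAc)3 (trivalent manganese) oxidises a cinnamyl benzylmalonate to the malonyl radical, which closes a lactone onto the alkene. The benzylic radical then attacks ring A para to OMe, and Cu(OAc)2 (divalent copper) rearomatises the ring to give A2.
- Merits: two C–C bonds, two rings and three stereocentres form in one step from an acyclic diester, and the radical closure onto ring A has no competition from ring C.
- Weak points: stoichiometric oxidants, facial control that rests on an 8-phenylmenthyl auxiliary (whichever antipode gives the drawn configuration of A2) acting on a radical, a cis lactone, and a quaternary C3 that must lose its extra carboxyl and be epimerised.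
- Comparison: this road builds more complexity per step than the chosen plan. The chosen plan draws its absolute configuration from a reliable catalytic step passed on by a stereospecific displacement, and it has no quaternary centre to dismantle.

**Alternative 3:** Ring A is made last (cuts C4a–C8a and C7–C8). A 3-bromo-4-methoxy-2-pyrone tethered to an alkyne on C1 undergoes intramolecular Diels–Alder addition and loses CO2 to give A3.
- Merits: the substitution pattern of ring A is unambiguous, and the three stereocentres and both acetates would already be in place, so nothing is epimerised afterwards.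
- Weak points: the stereotriad must be built on an open chain by separate asymmetric steps, the cycloaddition needs high temperature, and the C7 bromide must still become a hydroxyl group while base-sensitive acetates are present.
- Comparison: both roads contain a late halogen-to-oxygen exchange, so neither has the edge there, and this road is safer on the regiochemistry of ring A. The chosen plan is shorter and convergent, with two commodity aromatics and a bromomalonate.

Key step: step 7

Assumption: the sense of induction in step 3 follows the usual shielding model for diarylprolinol silyl ether iminium ions (the (S)-catalyst gives the (2R,3S)-2-formyl-3-arylcyclopropane), so the (R)-catalyst is used; if the sense proves opposite, the antipodal catalyst is used and nothing else changes.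

Remark: C2 and C3 of 11, 12 and 13 are written without configuration where they are α to carbonyl groups and are equilibrated in step 10.

**Step 1**
Reactants: 1 3,5-dibromo-4-hydroxybenzaldehyde
Product: 2 2,6-dibromo-4-formylphenyl methanesulfonate
Conditions: MsCl (1.2 equiv), Et3N (1.5 equiv), CH2Cl2, 0 °C to rt
Reagents that add atoms: methanesulfonyl chloride, CS(=O)(=O)Cl
Why: O-sulfonylation of an acidic phenol; the mesylate is stable to superacid and turns the para oxygen from a donor into an acceptor, which the later SN2-type ring opening needs.

**Step 2**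
Reactants: 2 2,6-dibromo-4-formylphenyl methanesulfonate
Product: 3 (E)-3-[3,5-dibromo-4-(methanesulfonyloxy)phenyl]prop-2-enal
Conditions: Ph3P=CHCHO (1.2 equiv), toluene, 80 °C
Reagents that add atoms: (triphenylphosphoranylidene)acetaldehyde, O=CC=P(c1ccccc1)(c1ccccc1)c1ccccc1
Why: Wittig olefination with a stabilised ylide gives the E-enal; the electron-poor aryl aldehyde is more electrophilic than the product enal, so a second homologation should be minor.

**Step 3**
Reactants: 3 (E)-3-[3,5-dibromo-4-(methanesulfonyloxy)phenyl]prop-2-enal; 4 dimethyl bromomalonate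
Product: 5 dimethyl (2S,3R)-2-formyl-3-[3,5-dibromo-4-(methanesulfonyloxy)phenyl]cyclopropane-1,1-dicarboxylate
Conditions: (R)-2-[diphenyl(trimethylsilyloxy)methyl]pyrrolidine (20 mol%), 2,6-lutidine (1.1 equiv), CH2Cl2, 0 °C to rt
Reagents that add atoms: none
Why: Amine-catalysed Michael-initiated ring closure: the bromomalonate adds to the β-carbon of the iminium ion on the face away from the CPh2(OSiMe3) group and the resulting enamine displaces bromide (3-exo-tet), giving the trans cyclopropane with the aryl-bearing carbon R and the formyl-bearing carbon S.

**Step 4**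
Reactants: 5 dimethyl (2S,3R)-2-formyl-3-[3,5-dibromo-4-(methanesulfonyloxy)phenyl]cyclopropane-1,1-dicarboxylate
Product: 6 (1S,3R)-3-[3,5-dibromo-4-(methanesulfonyloxy)phenyl]-2,2-bis(methoxycarbonyl)cyclopropane-1-carboxylic acid
Conditions: NaClO2, NaH2PO4, 2-methyl-2-butene, t-BuOH–H2O, 0 °C to rt
Reagents that add atoms: sodium chlorite, [Na+].[O-]Cl=O
Why: Pinnick oxidation of the aldehyde under buffered conditions that touch neither the cyclopropane nor the aryl mesylate; both stereocentres are untouched.

**Step 5**
Reactants: 6 (1S,3R)-3-[3,5-dibromo-4-(methanesulfonyloxy)phenyl]-2,2-bis(methoxycarbonyl)cyclopropane-1-carboxylic acid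
Product: 7 trimethyl (2S,3R)-3-[3,5-dibromo-4-(methanesulfonyloxy)phenyl]cyclopropane-1,1,2-tricarboxylate
Conditions: MeI (3 equiv), KHCO3 (2 equiv), DMF, rt
Reagents that add atoms: iodomethane, CI
Why: SN2 O-methylation of the carboxylate; hydrogencarbonate is too weak a base to cleave the activated aryl mesylate or to open the cyclopropane.

**Step 6**
Reactants: 8 guaiacol (2-methoxyphenol)
Product: 9 2-methoxyphenyl methanesulfonate
Conditions: MsCl (1.2 equiv), Et3N (1.5 equiv), CH2Cl2, 0 °C to rt
Reagents that add atoms: methanesulfonyl chloride, CS(=O)(=O)Cl
Why: O-sulfonylation; the mesyloxy group is a much weaker donor than methoxy, so 9 reacts with electrophiles para to OMe, and it survives CF3SO3H.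

**Step 7**
Reactants: 7 trimethyl (2S,3R)-3-[3,5-dibromo-4-(methanesulfonyloxy)phenyl]cyclopropane-1,1,2-tricarboxylate; 9 2-methoxyphenyl methanesulfonate
Product: 11 dimethyl (1S,2S)-1-[3,5-dibromo-4-(methanesulfonyloxy)phenyl]-7-(methanesulfonyloxy)-6-methoxy-4-oxo-1,2,3,4-tetrahydronaphthalene-2,3-dicarboxylate (C3 epimers), via ring-opened triester 10 (not isolated)
Conditions: 9 (1.2 equiv), CF3SO3H (0.2 equiv), (CF3)2CHOH (HFIP), 40 °C; evaporate; CF3SO3H (20 equiv), ClCH2CH2Cl (0.02 M), 50 °C; cold MeOH quench
Reagents that add atoms: none
Why: Proposed new method: each half is a known reaction type (Brønsted acid/HFIP arylative ring opening of donor–acceptor cyclopropanes with inversion, and strong-acid cycliacylation of aryl-substituted esters and malonates to 1-tetralones), but their pairing in one flask on a cyclopropane-1,1,2-triester is untested. In stage 1 the acid activates the geminal diester of 7, the bond between the aryl-bearing carbon and the diester carbon is polarised, and 9 attacks the aryl-bearing carbon through the position para to its methoxy group from the side opposite the departing malonate, giving 10. In stage 2 excess CF3SO3H ionises one geminal ester to an acylium (or acylketene) ion, which attacks ring A ortho to the new bond and para to the mesyloxy group, a six-membered Friedel–Crafts closure of ring B with loss of methanol. C1 of 11 is set by inversion at the enantioenriched aryl-bearing carbon of 7 (S in 11); the electron-poor dibromoaryl group cannot support a free benzylic cation, so the SN2-like path and the enantiomeric purity should be kept. C2 keeps its cyclopropane configuration (1,2-cis) and C3 is a β-keto ester carbon; both are corrected in step 10. The step needs attack of 9 para to OMe (the mesyloxy group deactivates its own para position), cleavage of the bond to the doubly activated carbon and not the bond to the singly activated one, acylation of ring A and not ring C (ring C carries two bromines and a mesyloxy group and no methoxy groups at this stage), and six-membered closure from a malonate ester over five-membered closure from the C2 ester. Near-stoichiometric 9 and dilution in stage 2 limit intermolecular acylation of surplus 9, and the methanol quench returns any activated acyl species at C3 to the methyl ester.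

**Step 8**
Reactants: 11 dimethyl (1S,2S)-1-[3,5-dibromo-4-(methanesulfonyloxy)phenyl]-7-(methanesulfonyloxy)-6-methoxy-4-oxo-1,2,3,4-tetrahydronaphthalene-2,3-dicarboxylate
Product: 12 dimethyl (1S)-7-hydroxy-1-(4-hydroxy-3,5-dimethoxyphenyl)-6-methoxy-4-oxo-1,2,3,4-tetrahydronaphthalene-2,3-dicarboxylate (C2/C3 epimers, keto–enol mixture)
Conditions: NaOMe (12 equiv), CuBr (0.3 equiv), MeOH–DMF, 100 °C, argon; then aq. HCl
Reagents that add atoms: sodium methoxide, [Na+].[O-]C
Why: Ullmann-type copper-catalysed methoxylation of an ortho,ortho'-dibromophenoxide, the classical way from 3,5-dibromo-4-hydroxyaryl compounds to the syringyl pattern; hot methoxide first cleaves both aryl mesylates at sulfur, the β-keto ester is protected as its enolate, methyl esters are degenerate towards methoxide, and C1 is not acidic enough to epimerise.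

**Step 9**
Reactants: 12 dimethyl (1S)-7-hydroxy-1-(4-hydroxy-3,5-dimethoxyphenyl)-6-methoxy-4-oxo-1,2,3,4-tetrahydronaphthalene-2,3-dicarboxylate
Product: 13 dimethyl (1S)-7-hydroxy-1-(4-hydroxy-3,5-dimethoxyphenyl)-6-methoxy-1,2,3,4-tetrahydronaphthalene-2,3-dicarboxylate (C2/C3 epimers)
Conditions: H2 (3 atm), 10% Pd/C, AcOH, HClO4 (cat.), 50 °C
Reagents that add atoms: none
Why: Acid-promoted hydrogenolysis of an aryl ketone over Pd/C (ketone to benzylic alcohol to methylene), eased by the para hydroxyl group on ring A; esters, aryl ethers and the diarylmethine C1 are not affected.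

**Step 10**
Reactants: 13 dimethyl (1S)-7-hydroxy-1-(4-hydroxy-3,5-dimethoxyphenyl)-6-methoxy-1,2,3,4-tetrahydronaphthalene-2,3-dicarboxylate
Product: 14 dimethyl (1S,2R,3R)-7-hydroxy-1-(4-hydroxy-3,5-dimethoxyphenyl)-6-methoxy-1,2,3,4-tetrahydronaphthalene-2,3-dicarboxylate
Conditions: NaOMe (5 equiv), MeOH, reflux, argon; AcOH quench
Reagents that add atoms: none
Why: Thermodynamic epimerisation through the ester enolates; C1 is fixed, so both ester groups settle trans to their neighbours in the all-equatorial 1,2-trans-2,3-trans isomer, the expected equilibrium outcome for 1-aryltetralin-2,3-diesters.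

**Step 11**
Reactants: 14 dimethyl (1S,2R,3R)-7-hydroxy-1-(4-hydroxy-3,5-dimethoxyphenyl)-6-methoxy-1,2,3,4-tetrahydronaphthalene-2,3-dicarboxylate
Product: 15 (1S,2R,3R)-7-hydroxy-1-(4-hydroxy-3,5-dimethoxyphenyl)-6-methoxy-1,2,3,4-tetrahydronaphthalene-2,3-dimethanol
Conditions: LiAlH4 (6 equiv), THF, 0 °C to 50 °C; aq. potassium sodium tartrate
Reagents that add atoms: none
Why: Hydride reduction of both esters to primary alcohols; the phenols ride through as aluminium phenoxides, and after reduction no stereocentre is α to a carbonyl group.

**Step 12**
Reactants: 15 (1S,2R,3R)-7-hydroxy-1-(4-hydroxy-3,5-dimethoxyphenyl)-6-methoxy-1,2,3,4-tetrahydronaphthalene-2,3-dimethanol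
Product: 16 [(1S,2R,3R)-7-acetoxy-1-(4-acetoxy-3,5-dimethoxyphenyl)-6-methoxy-1,2,3,4-tetrahydronaphthalene-2,3-diyl]bis(methylene) diacetate
Conditions: Ac2O, pyridine, DMAP (cat.), rt
Reagents that add atoms: acetic anhydride, CC(=O)OC(C)=O
Why: Exhaustive acylation under nucleophilic catalysis; making all four hydroxyl groups alike avoids any selectivity question at this stage.

**Step 13**
Reactants: 16 [(1S,2R,3R)-7-acetoxy-1-(4-acetoxy-3,5-dimethoxyphenyl)-6-methoxy-1,2,3,4-tetrahydronaphthalene-2,3-diyl]bis(methylene) diacetate
Product: 17 [(1S,2R,3R)-7-hydroxy-1-(4-hydroxy-3,5-dimethoxyphenyl)-6-methoxy-1,2,3,4-tetrahydronaphthalene-2,3-diyl]bis(methylene) diacetate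
Conditions: pyrrolidine (6 equiv), CH2Cl2, 0 °C to rt
Reagents that add atoms: none
Why: Chemoselective aminolysis: aryl acetates are activated esters with a phenoxide leaving group and are cleaved by a secondary amine much faster than primary alkyl acetates.

## Compound list

1 | 3,5-dibromo-4-hydroxybenzaldehyde | O=Cc1cc(Br)c(O)c(Br)c1 | starting material
2 | 2,6-dibromo-4-formylphenyl methanesulfonate | O=Cc1cc(Br)c(OS(C)(=O)=O)c(Br)c1 | intermediate
3 | (E)-3-[3,5-dibromo-4-(methanesulfonyloxy)phenyl]prop-2-enal | O=C/C=C/c1cc(Br)c(OS(C)(=O)=O)c(Br)c1 | intermediate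
4 | dimethyl bromomalonate | COC(=O)C(Br)C(=O)OC | starting material
5 | dimethyl (2S,3R)-2-formyl-3-[3,5-dibromo-4-(methanesulfonyloxy)phenyl]cyclopropane-1,1-dicarboxylate | O=C[C@H]1[C@H](c2cc(Br)c(OS(C)(=O)=O)c(Br)c2)C1(C(=O)OC)C(=O)OC | intermediate
6 | (1S,3R)-3-[3,5-dibromo-4-(methanesulfonyloxy)phenyl]-2,2-bis(methoxycarbonyl)cyclopropane-1-carboxylic acid | OC(=O)[C@H]1[C@H](c2cc(Br)c(OS(C)(=O)=O)c(Br)c2)C1(C(=O)OC)C(=O)OC | intermediate
7 | trimethyl (2S,3R)-3-[3,5-dibromo-4-(methanesulfonyloxy)phenyl]cyclopropane-1,1,2-tricarboxylate (aryl and C2 ester trans) | COC(=O)[C@H]1[C@H](c2cc(Br)c(OS(C)(=O)=O)c(Br)c2)C1(C(=O)OC)C(=O)OC | intermediate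
8 | guaiacol (2-methoxyphenol) | COc1ccccc1O | starting material
9 | 2-methoxyphenyl methanesulfonate | COc1ccccc1OS(C)(=O)=O | intermediate
10 | trimethyl (2S,3R)-3-[3,5-dibromo-4-(methanesulfonyloxy)phenyl]-3-[3-(methanesulfonyloxy)-4-methoxyphenyl]propane-1,1,2-tricarboxylate | COc1ccc(cc1OS(C)(=O)=O)[C@H](c1cc(Br)c(OS(C)(=O)=O)c(Br)c1)[C@H](C(=O)OC)C(C(=O)OC)C(=O)OC | intermediate (not isolated)
11 | dimethyl (1S,2S)-1-[3,5-dibromo-4-(methanesulfonyloxy)phenyl]-7-(methanesulfonyloxy)-6-methoxy-4-oxo-1,2,3,4-tetrahydronaphthalene-2,3-dicarboxylate (1,2-cis, C3 unassigned) | COc1cc2c(cc1OS(C)(=O)=O)[C@H](c1cc(Br)c(OS(C)(=O)=O)c(Br)c1)[C@H](C(=O)OC)C(C(=O)OC)C2=O | intermediate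
12 | dimethyl (1S)-7-hydroxy-1-(4-hydroxy-3,5-dimethoxyphenyl)-6-methoxy-4-oxo-1,2,3,4-tetrahydronaphthalene-2,3-dicarboxylate (C2, C3 unassigned) | COc1cc2c(cc1O)[C@H](c1cc(OC)c(O)c(OC)c1)C(C(=O)OC)C(C(=O)OC)C2=O | intermediate
13 | dimethyl (1S)-7-hydroxy-1-(4-hydroxy-3,5-dimethoxyphenyl)-6-methoxy-1,2,3,4-tetrahydronaphthalene-2,3-dicarboxylate (C2, C3 unassigned) | COc1cc2c(cc1O)[C@H](c1cc(OC)c(O)c(OC)c1)C(C(=O)OC)C(C(=O)OC)C2 | intermediate
14 | dimethyl (1S,2R,3R)-7-hydroxy-1-(4-hydroxy-3,5-dimethoxyphenyl)-6-methoxy-1,2,3,4-tetrahydronaphthalene-2,3-dicarboxylate (all-trans) | COc1cc2c(cc1O)[C@H](c1cc(OC)c(O)c(OC)c1)[C@@H](C(=O)OC)[C@H](C(=O)OC)C2 | intermediate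
15 | (1S,2R,3R)-7-hydroxy-1-(4-hydroxy-3,5-dimethoxyphenyl)-6-methoxy-1,2,3,4-tetrahydronaphthalene-2,3-dimethanol | COc1cc2c(cc1O)[C@H](c1cc(OC)c(O)c(OC)c1)[C@@H](CO)[C@H](CO)C2 | intermediate
16 | [(1S,2R,3R)-7-acetoxy-1-(4-acetoxy-3,5-dimethoxyphenyl)-6-methoxy-1,2,3,4-tetrahydronaphthalene-2,3-diyl]bis(methylene) diacetate | COc1cc2c(cc1OC(C)=O)[C@H](c1cc(OC)c(OC(C)=O)c(OC)c1)[C@@H](COC(C)=O)[C@H](COC(C)=O)C2 | intermediate
17 | [(1S,2R,3R)-7-hydroxy-1-(4-hydroxy-3,5-dimethoxyphenyl)-6-methoxy-1,2,3,4-tetrahydronaphthalene-2,3-diyl]bis(methylene) diacetate | COc1cc2c(cc1O)[C@H](c1cc(OC)c(O)c(OC)c1)[C@@H](COC(C)=O)[C@H](COC(C)=O)C2 | target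

## Step count and risks

Total: 13 steps. Longest linear sequence: 12 steps (steps 1–5 and 7–13, from 1 to 17); the arene branch (step 6) is one step.

**Step 7 (key step, new pairing).** Two processes are most likely to fail.
- The ring opening may be slow, because a deactivated dibromoaryl donor meets a weakly nucleophilic arene; lactonisation by an ester oxygen or solvolysis can then overtake it.
- The acylation may stall at a ring position that is only weakly activated (para to a mesyloxy group), or be diverted to intermolecular acylation of surplus 9.

Fallback with known chemistry, from 7 and 9 back to 11: the ring opening is run alone under catalytic CF3SO3H in HFIP with a large excess of 9, and 10 is isolated and freed of 9. One malonate ester is saponified selectively with one equivalent of LiOH at 0 °C (malonate esters hydrolyse fastest) to give the malonic half-acid F1. Oxalyl chloride converts it into the acid chloride F2, and SnCl4 in CH2Cl2 closes ring B by a conventional Friedel–Crafts acylation to give 11.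

**Step 8.** The enolate and phenoxides can be oxidised (aromatisation of ring B would erase C1), reductive loss of bromine can leave ring C under-methoxylated, traces of hydroxide can cut the esters, and the methyl sulfonate formed in the mesylate cleavage can O-methylate a phenoxide. Fallback that changes the order, from 11 back to 14: 11 is reduced with NaBH4 to the C4 alcohol F3. Acid-catalysed dehydration (TsOH, toluene, reflux) gives the 1,2-dihydronaphthalene diester F4, and hydrogenation over PtO2, which spares aryl bromides, gives the ketone-free dibromo diester F5. The NaOMe/CuBr exchange is then run on this simple diester, where it also equilibrates C2 and C3, and the sequence rejoins the route at 14.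

**Step 9.** The hydrogenolysis may stop at the benzylic alcohol, or the strongly enolised keto ester may be taken up slowly, with ring hydrogenation as the side process on forcing. Fallback, from 12 back to 13: NaBH4 reduction gives the benzylic alcohol F6, and ionic hydrogenation with Et3SiH and CF3CO2H removes the hydroxyl group through the cation, which is stabilised by the para hydroxyl group of ring A.

**Step 13.** The hindered syringyl acetate may cleave slowly, so that on longer exposure the primary acetates begin to be lost or acyl groups migrate. Fallback, from 15 directly to 17: lipase-catalysed transesterification (Candida antarctica lipase B, vinyl acetate) acylates primary alcohols and leaves phenols free, so 16 is bypassed and no new compound is made (listed as F0).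

## Further compounds

F1 | step 7 | (3S,4R)-4-[3,5-dibromo-4-(methanesulfonyloxy)phenyl]-4-[3-(methanesulfonyloxy)-4-methoxyphenyl]-2,3-bis(methoxycarbonyl)butanoic acid (C2 epimers) | COc1ccc(cc1OS(C)(=O)=O)[C@H](c1cc(Br)c(OS(C)(=O)=O)c(Br)c1)[C@H](C(=O)OC)C(C(=O)O)C(=O)OC
F2 | step 7 | acid chloride of F1, dimethyl 2-(chlorocarbonyl)-3-{(R)-[3,5-dibromo-4-(methanesulfonyloxy)phenyl][3-(methanesulfonyloxy)-4-methoxyphenyl]methyl}butanedioate (3S, C2 epimers) | COc1ccc(cc1OS(C)(=O)=O)[C@H](c1cc(Br)c(OS(C)(=O)=O)c(Br)c1)[C@H](C(=O)OC)C(C(=O)Cl)C(=O)OC
F3 | step 8 | dimethyl (1S,2S)-1-[3,5-dibromo-4-(methanesulfonyloxy)phenyl]-4-hydroxy-7-(methanesulfonyloxy)-6-methoxy-1,2,3,4-tetrahydronaphthalene-2,3-dicarboxylate (C3, C4 unassigned) | COc1cc2c(cc1OS(C)(=O)=O)[C@H](c1cc(Br)c(OS(C)(=O)=O)c(Br)c1)[C@H](C(=O)OC)C(C(=O)OC)C2O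
F4 | step 8 | dimethyl (1S,2S)-1-[3,5-dibromo-4-(methanesulfonyloxy)phenyl]-7-(methanesulfonyloxy)-6-methoxy-1,2-dihydronaphthalene-2,3-dicarboxylate | COc1cc2c(cc1OS(C)(=O)=O)[C@H](c1cc(Br)c(OS(C)(=O)=O)c(Br)c1)[C@H](C(=O)OC)C(C(=O)OC)=C2
F5 | step 8 | dimethyl (1S,2S)-1-[3,5-dibromo-4-(methanesulfonyloxy)phenyl]-7-(methanesulfonyloxy)-6-methoxy-1,2,3,4-tetrahydronaphthalene-2,3-dicarboxylate (C3 unassigned) | COc1cc2c(cc1OS(C)(=O)=O)[C@H](c1cc(Br)c(OS(C)(=O)=O)c(Br)c1)[C@H](C(=O)OC)C(C(=O)OC)C2
F6 | step 9 | dimethyl (1S)-4,7-dihydroxy-1-(4-hydroxy-3,5-dimethoxyphenyl)-6-methoxy-1,2,3,4-tetrahydronaphthalene-2,3-dicarboxylate (C2, C3, C4 unassigned) | COc1cc2c(cc1O)[C@H](c1cc(OC)c(O)c(OC)c1)C(C(=O)OC)C(C(=O)OC)C2O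
F0 | step 13 | none | none
A1 | alternative 1 | dimethyl (1S,3S)-7-(benzyloxy)-1-(4-hydroxy-3,5-dimethoxyphenyl)-6-methoxy-3-vinyl-3,4-dihydronaphthalene-2,2(1H)-dicarboxylate | COc1cc2c(cc1OCc3ccccc3)[C@H](c4cc(OC)c(O)c(OC)c4)C(C(=O)OC)(C(=O)OC)[C@H](C=C)C2
A2 | alternative 2 | 8-phenylmenthyl 6-(benzyloxy)-4-[4-(benzyloxy)-3,5-dimethoxyphenyl]-7-methoxy-1-oxo-1,3,3a,4,9,9a-hexahydronaphtho[2,3-c]furan-9a-carboxylate (cis ring fusion; 8-phenylmenthyl stereocentres left unspecified in the SMILES) | COc1cc2c(cc1OCc3ccccc3)[C@H](c4cc(OC)c(OCc5ccccc5)c(OC)c4)[C@H]6COC(=O)[C@@]6(C(=O)OC7CC(C)CCC7C(C)(C)c8ccccc8)C2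
A3 | alternative 3 | [(1S,2R,3R)-1-[4-(benzyloxy)-3,5-dimethoxyphenyl]-7-bromo-6-methoxy-1,2,3,4-tetrahydronaphthalene-2,3-diyl]bis(methylene) diacetate | COc1cc2c(cc1Br)[C@H](c3cc(OC)c(OCc4ccccc4)c(OC)c3)[C@@H](COC(C)=O)[C@H](COC(C)=O)C2
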